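**Retrosynthetic overview**
- Final disconnection: the C6(ring)–C1'(chain) bond of the fully substituted 2H-pyran-2-one. This gives the C6–H pyranone (3,4-dimethoxy-5-methyl-2H-pyran-2-one) and the 10-(methylsulfanyl)decyl radical. The radical is released with loss of CO2 from the N-hydroxyphthalimide ester of 11-(methylsulfanyl)undecanoic acid (redox-neutral photoredox C–H alkylation).
- Enabling feature: in the ring O1/C2–C6, the carbons C3 (OMe), C4 (OMe) and C5 (Me) are blocked. C6–H is therefore the only ring C–H; it is bonded to O1 and lies at the δ-end of the C2(=O)–C3=C4–C5=C6 dienoate (α-position of the 2-hydroxypyrylium form), which makes it the acceptor site. The adduct radical is captodatively stabilised at C3 (3-OMe/C2=O).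
- Ring order: the only ring is made before the coupling. The sequence is C3–C4 Claisen acylation (methyl methoxyacetate + a propionyl amide), C5–C6 formylation of the keto ester dianion, O1–C2 enol lactonisation, then O4-methylation.
- Chain: 11-bromoundecanoic acid, SN2 with methanethiolate, then activation as the redox-active ester.

Key step: step 6

Remark on the chemistry: the target has no stereocentre and no stereogenic double bond, so it is achiral and needs no enantiocontrol. The sp3 centres in 3, 4 and 11 are labile or transient and are erased.

**Step 1**
Reactants: 1 methyl methoxyacetate; 2 N-methoxy-N-methylpropanamide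
Product: 3 methyl 2-methoxy-3-oxopentanoate (racemic)
Conditions: 1 (1.2 equiv), LDA (commercial solution, 1.2 equiv), THF, −78 °C; 2, −78 → 0 °C; 1 M HCl
Reagents that add atoms: none
Why: Crossed Claisen-type acylation in which the lithium enolate of 1 adds to the N-methoxy-N-methyl amide 2 to give a chelated tetrahedral adduct that releases the β-keto ester only on the acidic quench, so that neither double addition nor enolate quenching by the product interferes; the new centre at C2 is racemic, configurationally labile and becomes sp2 in step 2.

**Step 2**
Reactants: 3 methyl 2-methoxy-3-oxopentanoate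
Product: 5 4-hydroxy-3-methoxy-5-methyl-2H-pyran-2-one, via keto aldehyde 4 (not isolated)
Conditions: LDA (commercial solution, 2.2 equiv), THF, −78 → 0 °C; HC(O)N(OMe)Me, −78 → 0 °C; 1 M HCl; crude 4, DBU (1.2 equiv), toluene, 80 °C; 1 M HCl work-up
Reagents that add atoms: N-methoxy-N-methylformamide, O=CN(C)OC
Why: γ-Acylation of a β-keto ester 1,3-dianion, whose more basic terminal carbanion (the CH2 of the ethyl ketone) attacks the formamide, followed by base-mediated 6-exo-trig enol lactonisation of the hydroxymethylene tautomer of 4 onto the methyl ester (O1–C2 bond), which is driven by formation of the aromatic 4-hydroxy-2-pyranone and erases both labile sp3 centres.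

**Step 3**
Reactants: 5 4-hydroxy-3-methoxy-5-methyl-2H-pyran-2-one
Product: 6 3,4-dimethoxy-5-methyl-2H-pyran-2-one
Conditions: Me2SO4 (1.2 equiv), K2CO3 (1.5 equiv), acetone, reflux
Reagents that add atoms: dimethyl sulfate, COS(=O)(=O)OC
Why: O-Alkylation (Williamson type) of the potassium pyronate, for which the dimethyl sulfate/K2CO3/acetone protocol is the standard way to 4-methoxy-2-pyranones (attack through O4 keeps the lactone), while C-methylation at C3 is blocked by the 3-OMe group.

**Step 4**
Reactants: 7 11-bromoundecanoic acid
Product: 8 11-(methylsulfanyl)undecanoic acid
Conditions: NaSMe (2.2 equiv), DMF, 0 → 25 °C; 1 M HCl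
Reagents that add atoms: sodium methanethiolate, C[S-].[Na+]
Why: SN2 displacement of the primary bromide by the soft thiolate, the first equivalent of which merely converts the acid into its inert carboxylate.

**Step 5**
Reactants: 8 11-(methylsulfanyl)undecanoic acid
Product: 9 1,3-dioxoisoindolin-2-yl 11-(methylsulfanyl)undecanoate
Conditions: N-hydroxyphthalimide (1.05 equiv), DIC (1.1 equiv), DMAP (10 mol %), CH2Cl2, 25 °C
Reagents that add atoms: N-hydroxyphthalimide, O=C1c2ccccc2C(=O)N1O
Why: Steglich-type carbodiimide esterification gives the N-acyloxyphthalimide (redox-active ester) under neutral, non-oxidising conditions that leave the sulfide untouched.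

**Step 6**
Reactants: 6 3,4-dimethoxy-5-methyl-2H-pyran-2-one; 9 1,3-dioxoisoindolin-2-yl 11-(methylsulfanyl)undecanoate
Product: 12 3,4-dimethoxy-5-methyl-6-[10-(methylsulfanyl)decyl]-2H-pyran-2-one (target), via decyl radical 10 (not isolated), via C6 adduct radical 11 (not isolated)
Conditions: 9 (1.5 equiv), fac-Ir(ppy)3 (1 mol %), TFA (2 equiv), MeCN, 450 nm LEDs, 25 °C, Ar
Reagents that add atoms: none
Why: Proposed new method: photoexcited fac-Ir(ppy)3 (about −1.7 V vs SCE) reduces the N-acyloxyphthalimide 9, which fragments to phthalimide anion, CO2 and the nucleophilic primary radical 10; 10 adds to C6 of the TFA-activated pyranone 6 to give the C5/C3-delocalised radical 11 (captodative at C3 between 3-OMe and C2=O), Ir(IV) (about +0.8 V) oxidises 11 to the cation, and loss of the C6 proton to phthalimide anion restores the pyranone, so that the step is redox-neutral overall. The closest known reaction type is the photoredox Minisci-type decarboxylative C–H alkylation of protonated azines, quinoxalinones, coumarins and chromones with N-hydroxyphthalimide esters; new here are the monocyclic 2-pyranone as acceptor and its C6–H as the site. No ring is closed and no stereocentre remains, since C6 is sp3 only in 11. The step needs site selectivity on the ring, and the substrate secures it: C6 is the only ring carbon that carries hydrogen, so only addition there can end in rearomatisation, and it is the sterically open δ-terminus of the O1–C6=C5–C4=C3–C2=O dienoate, whereas C3, C4 and C5 are fully substituted. It also needs chemoselectivity for the sulfide, which the oxidative-quenching cycle secures because its strongest oxidant, Ir(IV), lies far below the oxidation potential of a dialkyl sulfide (above +1.3 V), the reason why persulfate/silver, hypervalent-iodine or anodic Kolbe-type radical generation is avoided. A weak acid is chosen so that the carbonyl is polarised without building up an easily reduced pyrylium salt that would quench the catalyst unproductively.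

**Compound list**
1 | methyl methoxyacetate | COCC(=O)OC | starting material
2 | N-methoxy-N-methylpropanamide | CCC(=O)N(C)OC | starting material
3 | methyl 2-methoxy-3-oxopentanoate (racemic, labile centre) | CCC(=O)C(OC)C(=O)OC | intermediate
4 | methyl 2-methoxy-4-methyl-3,5-dioxopentanoate (keto aldehyde, enol/stereoisomer mixture, not isolated) | O=CC(C)C(=O)C(OC)C(=O)OC | intermediate
5 | 4-hydroxy-3-methoxy-5-methyl-2H-pyran-2-one | COc1c(O)c(C)coc1=O | intermediate
6 | 3,4-dimethoxy-5-methyl-2H-pyran-2-one | COc1c(C)coc(=O)c1OC | intermediate
7 | 11-bromoundecanoic acid | OC(=O)CCCCCCCCCCBr | starting material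
8 | 11-(methylsulfanyl)undecanoic acid | CSCCCCCCCCCCC(=O)O | intermediate
9 | 1,3-dioxoisoindolin-2-yl 11-(methylsulfanyl)undecanoate | CSCCCCCCCCCCC(=O)ON1C(=O)c2ccccc2C1=O | intermediate
10 | 10-(methylsulfanyl)decyl radical (not isolated) | CSCCCCCCCCC[CH2] | intermediate
11 | 3,4-dimethoxy-5-methyl-6-[10-(methylsulfanyl)decyl]-2-oxo-5,6-dihydro-2H-pyran-5-yl radical (C5/C3-delocalised, racemic at C6, not isolated) | CSCCCCCCCCCCC1OC(=O)C(OC)=C(OC)[C]1C | intermediate
12 | 3,4-dimethoxy-5-methyl-6-[10-(methylsulfanyl)decyl]-2H-pyran-2-one | COc1c(C)c(CCCCCCCCCCSC)oc(=O)c1OC | target

**Step count**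
- Total step count: 6.
- Longest linear sequence: 4 steps (1 → 2 → 3 → 6). The chain branch takes 3 steps (4 → 5 → 6).

**Steps most likely to fail**

1. Step 6 (Proposed new method).
   - Risk: addition of the primary radical to the donor-substituted ring may be too slow. The radical would then be lost to hydrogen abstraction, reduction or dimerisation. Unproductive quenching of the catalyst or sensitised photodimerisation of the pyranone may also compete.
   - Fallback: it sets out from 6 and 9 and comes back at 12. Compound 6 is deprotonated at C6 with TMPZnCl·LiCl (THF, 25 °C), a zincation next to the ring oxygen of the kind known for chromones and related base-sensitive oxygen heterocycles. This gives (3,4-dimethoxy-5-methyl-2-oxo-2H-pyran-6-yl)zinc chloride F1. Without isolation it is coupled with 9 under NiCl2·glyme/4,4'-di-tert-butyl-2,2'-bipyridine (THF/DMF, 25 °C). This is the known nickel-catalysed decarboxylative Negishi-type coupling of redox-active esters with (hetero)arylzinc reagents. It forms the same C6–C1' bond by capture of the radical at nickel instead of by addition to the ring.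

2. Step 2.
   - Risk: proton transfer between dianion and adduct may occur, formylation may be incomplete, or retro-Claisen loss of the formyl group may occur during the base-mediated lactonisation.
   - Fallback: it sets out from 3 and comes back at 5. Compound 3 is heated with tert-butoxybis(dimethylamino)methane (Bredereck's reagent, toluene, 90 °C). C2 carries no second hydrogen, so an adduct there cannot eliminate and reverts, and aminomethylenation ends at C4. The product is methyl (4E)-5-(dimethylamino)-2-methoxy-4-methyl-3-oxopent-4-enoate F2. Aqueous HCl/THF then hydrolyses the enaminone to the hydroxymethylene ketone, which lactonises with loss of methanol to 5. No strong base is involved.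

3. Step 3.
   - Risk: methylation of the ambident pyronate may occur at the lactone carbonyl oxygen instead of O4 (poor O4/O2 site selectivity).
   - Fallback: it sets out from 5 and comes back at 6. The SN2 alkylation of the free potassium salt is replaced by a Mitsunobu redox condensation with methanol (PPh3, DIAD, THF, 0 → 25 °C). Here the neutral vinylogous acid attacks the methoxyphosphonium ion, a reaction type known to functionalise 4-hydroxy-2-pyranones at O4. No new compound is made on this way (F0).

**Further compounds**
F1 | step 6 | (3,4-dimethoxy-5-methyl-2-oxo-2H-pyran-6-yl)zinc chloride | COc1c(C)c([Zn]Cl)oc(=O)c1OC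
F2 | step 2 | methyl (4E)-5-(dimethylamino)-2-methoxy-4-methyl-3-oxopent-4-enoate | CN(C)/C=C(\C)C(=O)C(OC)C(=O)OC
F0 | step 3 | none | none
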